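**Retrosynthetic overview**
1. Juglanin A ⇐ aqueous-acid unmasking (C(NC)Ts → C=O, MOM ether → phenol) of a macrocyclic α-tosyl isocyanide.
2. That macrocycle ⇐ TosMIC (a carbonyl 1,1-dianion equivalent that becomes the ketone carbon C-5) + a diaryl ether dibromide. Both C4–C5 and C5–C6 are made by C-alkylation, and the second alkylation closes the 15-membered ring, which is the only ring formed and is formed last.
3. Dibromide ⇐ Appel bromination ⇐ MOM-directed ortho-lithiation of the diaryl ether and alkylation with 1,4-dibromobutane (ring B four-carbon arm).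
4. Diaryl ether ⇐ Ullmann coupling of mono-MOM 2-methoxyresorcinol with 2-(3-bromo-4-methoxyphenyl)ethanol (ring A with its two-carbon arm).

Assumption: the target SMILES contains no stereocentre or double-bond geometry, so juglanin A is made as the achiral compound drawn and no stereocontrol is needed; compounds 1, 3, 5 and 9 are taken as catalogue chemicals.

**Route**

Step 1
Reactants: 1 2-methoxybenzene-1,3-diol (2-methoxyresorcinol)
Product: 2 2-methoxy-3-(methoxymethoxy)phenol
Conditions: 1 (2 equiv), NaH (1.0 equiv), DMF, 0 °C; MOMCl (1.0 equiv), 0 °C to rt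
Reagents that add atoms: chloromethyl methyl ether (MOMCl), COCCl
Why: Williamson-type O-alkylation (MOM protection) of the mono-phenoxide of a symmetric diol used in excess, so only one mono-ether can form and the surplus diol is recovered.

Step 2
Reactants: 2 2-methoxy-3-(methoxymethoxy)phenol; 3 2-(3-bromo-4-methoxyphenyl)ethan-1-ol
Product: 4 2-{4-methoxy-3-[2-methoxy-3-(methoxymethoxy)phenoxy]phenyl}ethan-1-ol
Conditions: CuI (10 mol %), picolinic acid (20 mol %), K3PO4 (2 equiv), DMSO, 100 °C
Reagents that add atoms: none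
Why: Ullmann-type copper-catalysed diaryl ether coupling, in which the CuI/picolinic acid system tolerates ortho-substituted electron-rich partners and the phenoxide reacts far faster than the free primary alcohol.

Step 3
Reactants: 4 2-{4-methoxy-3-[2-methoxy-3-(methoxymethoxy)phenoxy]phenyl}ethan-1-ol; 5 1,4-dibromobutane
Product: 7 2-{3-[4-(4-bromobutyl)-2-methoxy-3-(methoxymethoxy)phenoxy]-4-methoxyphenyl}ethan-1-ol, via dilithiated aryl ether 6 (not isolated)
Conditions: n-BuLi (2.3 equiv), THF, −20 to 0 °C; then cannulated into 5 (6 equiv), THF, 0 °C to rt; H2O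
Reagents that add atoms: none
Why: Directed ortho-metalation followed by SN2 alkylation: after the first equivalent of n-BuLi turns the alcohol into a spectator alkoxide, the MOM ether (the strongest director present) guides lithiation to the only ortho hydrogen it has, and the aryllithium is alkylated by one end of the excess dibromide.

Step 4
Reactants: 7 2-{3-[4-(4-bromobutyl)-2-methoxy-3-(methoxymethoxy)phenoxy]-4-methoxyphenyl}ethan-1-ol
Product: 8 1-(4-bromobutyl)-4-[5-(2-bromoethyl)-2-methoxyphenoxy]-3-methoxy-2-(methoxymethoxy)benzene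
Conditions: CBr4, PPh3, 2,6-lutidine (0.2 equiv), CH2Cl2, 0 °C
Reagents that add atoms: carbon tetrabromide (CBr4), BrC(Br)(Br)Br
Why: Appel reaction, which converts the primary alcohol to the bromide through an alkoxyphosphonium ion under near-neutral conditions that spare the aryl MOM ether and the existing alkyl bromide.

Step 5
Reactants: 8 1-(4-bromobutyl)-4-[5-(2-bromoethyl)-2-methoxyphenoxy]-3-methoxy-2-(methoxymethoxy)benzene; 9 p-toluenesulfonylmethyl isocyanide (TosMIC)
Product: 13 juglanin A, via butyl-arm monoalkylated TosMIC 10 (not isolated), via ethyl-arm monoalkylated TosMIC 11 (not isolated), via macrocyclic tosyl isocyanide 12 (not isolated)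
Conditions: 8 + 9 (1.05 equiv) added by syringe pump over 12 h to NaH (3 equiv), n-Bu4NI (10 mol %), DMF, rt (final 3 mM); DMF evaporated, then crude in conc. aq HCl, THF/MeOH, 40 °C
Reagents that add atoms: water, O
Why: Van Leusen TosMIC ketone synthesis run as a macrocyclisation (known for cycloalkanones and cyclophane ketones from α,ω-dihalides): the TosMIC carbanion is C-alkylated by either bromide, the second deprotonation closes the 15-membered ring by intramolecular SN2 under high dilution, and aqueous HCl then hydrolyses the C(NC)Ts unit to the ketone and cleaves the MOM acetal in the same operation.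

**Compound list**
1 | 2-methoxybenzene-1,3-diol (2-methoxyresorcinol) | COc1c(O)cccc1O | starting material
2 | 2-methoxy-3-(methoxymethoxy)phenol | COCOc1cccc(O)c1OC | intermediate
3 | 2-(3-bromo-4-methoxyphenyl)ethan-1-ol | COc1ccc(CCO)cc1Br | starting material
4 | 2-{4-methoxy-3-[2-methoxy-3-(methoxymethoxy)phenoxy]phenyl}ethan-1-ol | COCOc1cccc(Oc2cc(CCO)ccc2OC)c1OC | intermediate
5 | 1,4-dibromobutane | BrCCCCBr | starting material
6 | dilithiated aryl ether: lithium 2-{3-[4-lithio-2-methoxy-3-(methoxymethoxy)phenoxy]-4-methoxyphenyl}ethoxide (not isolated) | [Li]OCCc1ccc(OC)c(Oc2ccc([Li])c(OCOC)c2OC)c1 | intermediate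
7 | 2-{3-[4-(4-bromobutyl)-2-methoxy-3-(methoxymethoxy)phenoxy]-4-methoxyphenyl}ethan-1-ol | OCCc1ccc(OC)c(Oc2ccc(CCCCBr)c(OCOC)c2OC)c1 | intermediate
8 | 1-(4-bromobutyl)-4-[5-(2-bromoethyl)-2-methoxyphenoxy]-3-methoxy-2-(methoxymethoxy)benzene | BrCCc1ccc(OC)c(Oc2ccc(CCCCBr)c(OCOC)c2OC)c1 | intermediate
9 | p-toluenesulfonylmethyl isocyanide (TosMIC) | Cc1ccc(cc1)S(=O)(=O)C[N+]#[C-] | starting material
10 | butyl-arm monoalkylated TosMIC: 5-{4-[5-(2-bromoethyl)-2-methoxyphenoxy]-3-methoxy-2-(methoxymethoxy)phenyl}-1-tosylpentyl isocyanide, racemic (not isolated) | BrCCc1ccc(OC)c(Oc2ccc(CCCCC([N+]#[C-])S(=O)(=O)c3ccc(C)cc3)c(OCOC)c2OC)c1 | intermediate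
11 | ethyl-arm monoalkylated TosMIC: 3-{3-[4-(4-bromobutyl)-2-methoxy-3-(methoxymethoxy)phenoxy]-4-methoxyphenyl}-1-tosylpropyl isocyanide, racemic (not isolated) | BrCCCCc1ccc(Oc2cc(CCC([N+]#[C-])S(=O)(=O)c3ccc(C)cc3)ccc2OC)c(OC)c1OCOC | intermediate
12 | macrocyclic tosyl isocyanide: the juglanin A ring system with C-5 of the seven-carbon bridge (future carbonyl carbon) bearing isocyano and p-tolylsulfonyl groups and the ring B phenol as its MOM ether, racemic (not isolated) | COc1ccc2cc1Oc1ccc(c(OCOC)c1OC)CCCCC([N+]#[C-])(CC2)S(=O)(=O)c1ccc(C)cc1 | intermediate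
13 | juglanin A (15-membered meta,para-bridged diaryl ether heptanoid; ketone at C-5 counted from ring B; ring B carries OH ortho to the chain and OMe next to it; ring A carries OMe ortho to the ether oxygen) | COc1ccc2cc1Oc1ccc(c(O)c1OC)CCCCC(=O)CC2 | target

**Totals**
Total step count: 5. Longest linear sequence: 5 steps (1 → 2 → 4 → 7 → 8 → 13).

**Three steps most likely to fail, with fallbacks**

Step 5 (one-pot double alkylation and ring closure). The risks are oligomerisation in competition with closure of the 15-membered ring and E2 loss of HBr from the 2-bromoethyl arm.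
The fallback sets out from 7 and comes back to the route at 12. It separates the two C-alkylations so that the ring-closing one is unimolecular on a purified precursor. Bromo alcohol 7 is added to the preformed sodium salt of TosMIC 9 (3 equiv 9, 2.5 equiv NaH, DMSO/THF, 0 °C to rt). The excess of 9 holds the reaction at mono-alkylation and the free alcohol is not deprotonated, giving 2-{3-[4-(5-isocyano-5-tosylpentyl)-2-methoxy-3-(methoxymethoxy)phenoxy]-4-methoxyphenyl}ethan-1-ol F1. Mesylation (MsCl, Et3N, CH2Cl2, 0 °C) gives 2-{3-[4-(5-isocyano-5-tosylpentyl)-2-methoxy-3-(methoxymethoxy)phenoxy]-4-methoxyphenyl}ethyl methanesulfonate F2. Slow addition of F2 to NaH in DMF (final 2 mM) closes the ring by intramolecular C-alkylation to 12, which is hydrolysed with conc. aq HCl as in step 5.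

Step 3 (ortho-lithiation and alkylation with a dihalide). The risks are sluggish SN2 of the aryllithium, elimination on the dibromide and interference from the lithium alkoxide.
The fallback sets out from 2 and comes back to the route at 8. It avoids organolithium chemistry and builds the four-carbon arm before the diaryl ether, using the fact that the required carbon is para to the free phenol of 2.
- Iodination of 2 (NIS, MeCN, 0 °C) gives 4-iodo-2-methoxy-3-(methoxymethoxy)phenol F3.
- Sonogashira coupling with but-3-yn-1-ol (Pd(PPh3)2Cl2, CuI, Et3N, 50 °C) gives 4-(4-hydroxybut-1-yn-1-yl)-2-methoxy-3-(methoxymethoxy)phenol F4.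
- Hydrogenation (H2, Pd/C, EtOAc) gives 4-(4-hydroxybutyl)-2-methoxy-3-(methoxymethoxy)phenol F5.
- Ullmann coupling of F5 with 3 under the step 2 conditions gives 4-{4-[5-(2-hydroxyethyl)-2-methoxyphenoxy]-3-methoxy-2-(methoxymethoxy)phenyl}butan-1-ol F6.
- Double Appel bromination (CBr4, PPh3, CH2Cl2, 0 °C) converts both primary alcohols and delivers 8.

Step 2 (Ullmann coupling of two ortho-substituted, electron-rich partners). The risk is low conversion or reduction of the aryl bromide.
The fallback sets out from 3 and comes back to the route at 4. It reverses the roles so that ring A is the aryl nucleophile in an oxidative coupling at room temperature. Bromide 3 is treated with n-BuLi (2.2 equiv, THF, −78 °C; the first equivalent forms the alkoxide, the second effects bromine–lithium exchange), then B(OiPr)3 and aqueous HCl, giving [5-(2-hydroxyethyl)-2-methoxyphenyl]boronic acid F7. Chan–Evans–Lam coupling of F7 with phenol 2 (Cu(OAc)2, pyridine, 4 Å molecular sieves, CH2Cl2, air, rt) gives 4.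

**Further compounds**
F1 | step 5 | 2-{3-[4-(5-isocyano-5-tosylpentyl)-2-methoxy-3-(methoxymethoxy)phenoxy]-4-methoxyphenyl}ethan-1-ol (racemic) | OCCc1ccc(OC)c(Oc2ccc(CCCCC([N+]#[C-])S(=O)(=O)c3ccc(C)cc3)c(OCOC)c2OC)c1
F2 | step 5 | 2-{3-[4-(5-isocyano-5-tosylpentyl)-2-methoxy-3-(methoxymethoxy)phenoxy]-4-methoxyphenyl}ethyl methanesulfonate (racemic) | CS(=O)(=O)OCCc1ccc(OC)c(Oc2ccc(CCCCC([N+]#[C-])S(=O)(=O)c3ccc(C)cc3)c(OCOC)c2OC)c1
F3 | step 3 | 4-iodo-2-methoxy-3-(methoxymethoxy)phenol | COCOc1c(I)ccc(O)c1OC
F4 | step 3 | 4-(4-hydroxybut-1-yn-1-yl)-2-methoxy-3-(methoxymethoxy)phenol | COCOc1c(C#CCCO)ccc(O)c1OC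
F5 | step 3 | 4-(4-hydroxybutyl)-2-methoxy-3-(methoxymethoxy)phenol | COCOc1c(CCCCO)ccc(O)c1OC
F6 | step 3 | 4-{4-[5-(2-hydroxyethyl)-2-methoxyphenoxy]-3-methoxy-2-(methoxymethoxy)phenyl}butan-1-ol | OCCCCc1ccc(Oc2cc(CCO)ccc2OC)c(OC)c1OCOC
F7 | step 2 | [5-(2-hydroxyethyl)-2-methoxyphenyl]boronic acid | COc1ccc(CCO)cc1B(O)O
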